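## The problem

Prostaglandin F1α (26) is a cyclopentane whose ring carbons C8, C9, C11 and C12 (prostaglandin numbering, C1 = carboxyl carbon) are contiguous stereocentres. The saturated seven-carbon acid chain on C8 and the hydroxyls on C9 and C11 lie on one face, the ω-chain on C12 on the other, and a fifth centre, C15 (S), sits outside the ring beyond an E alkene. The ring centres can pass configuration to one another: C8 can place C12 trans to itself, C12 can place O11 trans to itself, and a bulky hydride approaches a C9 ketone anti to the C8 chain. C15 is too remote for relay and needs a reagent. Several intermediates are fragile: a C9 ketone with oxygen on C11 eliminates to the enone under base, a C13 aldehyde next to O11 has the same weakness, C8 epimerises while it is α to an acyclic carbonyl, and the C15 allylic alcohol does not tolerate strong acid. Because the upper chain is saturated it can be carried from the start as a methyl ester, but its C6–H bonds then lie as close to C10 as those of C11. The enabling feature is that C12 bears two one-carbon arms that both end up oxygenated or oxidised: C11 (ring carbinol) and C13 (alkene carbon, reachable from CH2O). A C12 with two identical silyloxymethyl groups is therefore prochiral, and a carbenoid at C10 next to the C9 carbonyl can insert into an oxygen-activated C11–H bond of one arm. That forms C10–C11, closes the ring and fixes C11 and C12 under the direction of C8.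

## Retrosynthesis

**End game.** Acid 26 is taken back to its methyl ester 25 and this to the 11-silyl ether 24. The silyl group stays on O11 until the last C–C bond and the last reduction are done, so that neither the C13 aldehyde nor the enone carries a free β-hydroxyl.

**C15–O and C13=C14.** The C15 carbinol of 24 comes from enone 23 by a reagent-controlled reduction. The C13=C14 bond comes from aldehyde 21 and the commercial β-keto phosphonate 22. A preformed chiral ω-chain would cost a separate synthesis; the olefination route uses a purchasable C14–C20 unit and asks only for E selectivity and one face-selective reduction.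

**C13 oxidation state and C9.** Aldehyde 21 comes from diol 20 by oxidation of the only primary alcohol. Diol 20 comes from bis-silyl ether 19, in which the primary C13 ether is told from the secondary C11 ether by sterics. The 9α-alcohol of 19 comes from ketone 18 by hydride attack anti to the C8 chain. Ketone 18 is the keto ester 16 without its ester, removed by hydrogenolysis and decarboxylation.

**Key disconnection, C10–C11.** Cutting C10–C11 of 16 leads to the acyclic diazo keto ester 15, which has one stereocentre (C8) and a prochiral C12. Closing the ring at C8–C12 or C9–C10 would require C11 and C12 to be set beforehand; the C10–C11 cut lets one centre write two. Two choices protect the step: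
- The arms are silyl ethers rather than benzyl ethers, because a silyl ether oxygen activates the adjacent C–H bond but is a poor partner for oxonium ylide formation.
- The ester is benzyl rather than allyl, so the carbenoid meets no alkene and the ester can later be removed under neutral conditions.

The forward reaction must prefer C11–H to C6–H, pick one arm, and pick one hydrogen.

**C9–C10.** Diazo compound 15 comes from β-keto ester 14 by diazo transfer. 14 comes from aldehyde 12 and benzyl diazoacetate 13 by a Lewis-acid-mediated homologation. Entry through an acid and acyl substitution at C9 was set aside because C9 is flanked by a doubly branched carbon, and because the aldehyde is the oxidation level delivered by the alkylation chosen for C8.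

**C7–C8.** Aldehyde 12 comes from hydrazone 11, and 11 from hydrazone 7 and iodide 9 (from bromide 8). An azaenolate was chosen because it alkylates unactivated primary iodides at very low temperature and the auxiliary leaves under neutral conditions that spare the C1 ester. An imide enolate would be sluggish with such an electrophile, and an amide auxiliary would need hydrolytic or reductive cleavage that the C1 ester does not survive.

**Acyclic backbone.** Hydrazone 7 comes from aldehyde 5 and hydrazine 6. Aldehyde 5 comes from ester 4, alkene 3, and finally ketone 1 and phosphonate 2. No stereocentre exists before C8 is set.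

## Roads not taken

**Alternative 1:** The ring is cut at C8–C9 and C11=C12 together. Two molecules of succinaldehyde A1 are joined by an amine-catalysed enantioselective aldol reaction (C8–C9); an ammonium-salt-mediated intramolecular aldol condensation closes the cyclopentene (C11=C12), and O9 adds to C6 to give the bicyclic enal lactol A2.
- Merits: A2 arises in one operation with C8 and C9 set by the catalyst. The ω-chain can be added by conjugate addition to the enal and the upper chain by a lactol Wittig reaction, so the whole synthesis would be roughly half as long as the one chosen here.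
- Weak points for 26: A1 oligomerises readily, so throughput of the dimerisation is limited. The ω-chain must be brought as a separately made, enantiopure vinyl metal reagent. The C11 oxygen has to be introduced afterwards. The lactol Wittig reaction gives a 5,6-alkene that the 1-series lacks, so a site-selective hydrogenation beside the 13,14-alkene must be added.
- Comparison: in step count this road is clearly better. The chosen plan offers in return a saturated upper chain that is part of the skeleton from the alkylation onward, no alkene differentiation, no chiral ω-chain reagent, and C9, C11 and C12 all descending from one auxiliary-set centre.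

**Alternative 2:** The cuts are C7–C8 and C12–C13. The mixed iodoacetal A3 of a mono-silylated cis-cyclopentenediol is treated with a tin hydride. The C7 radical adds to C8 and closes the cis-fused tetrahydrofuran acetal; the resulting C12 radical is trapped by the 2-silyl enone A4 to give the bicyclic acetal A5.
- Merits: C8 and C12 and both chain attachments arise in one cascade, the 9,11-cis-dioxygenation is present from the start, and A4 brings the whole ω-chain skeleton.
- Weak points: the C12 radical must add to A4 faster than it is reduced, which calls for stoichiometric tin hydride at low concentration and excess A4. The α-silyl ketone of A5 still has to become the enone before C15 is reduced. The enantiopure cyclopentenediol monoether must be prepared. C6 is again joined to C5 by a Wittig reaction, which leaves the unwanted 5,6-alkene.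
- Comparison: the step count is similar or slightly lower, and the diol is secured earlier. The chosen plan avoids tin, radical-trapping kinetics and alkene differentiation, and closes the ring catalytically.

**Alternative 3:** Only C8–C12 is formed. Cyclooxygenase converts the all-cis C20 trienoic acid A6 under air into the endoperoxide hydroperoxide A7, forming O–C11, O–C9, C8–C12 and O–C15 and all five stereocentres. Reduction of both peroxide groups of A7 gives 26.
- Merits: two operations, complete stereocontrol and no protecting groups. No chemical plan can match this.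
- Weak points: the enzyme is inactivated during turnover and works at high dilution. A6 is itself a costly polyunsaturated acid, so the route is a biotransformation of an advanced lipid. A7 is a labile endoperoxide, and analogues are not accessible.
- Comparison: this road is better in brevity and selectivity. The chosen plan offers ordinary reagents, stable intermediates, scalability and independence from the enzyme and from A6.

Key step: step 10

## Route

Assumption: 1, 6, 13 (as a toluene solution) and 22 are taken as purchasable. TBS = tert-butyldimethylsilyl. Positions are given in prostaglandin numbering.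

Step 1
Reactants: 1 1,3-bis[(tert-butyldimethylsilyl)oxy]propan-2-one; 2 triethyl phosphonoacetate
Product: 3 ethyl 4-[(TBS)oxy]-3-{[(TBS)oxy]methyl}but-2-enoate
Conditions: NaH, THF, 0 °C to rt
Reagents that add atoms: none
Why: Horner–Wadsworth–Emmons olefination of a symmetrical ketone by the stabilised phosphonate anion; no alkene geometry arises because the β-carbon carries two identical arms.

Step 2
Reactants: 3 ethyl 4-[(TBS)oxy]-3-{[(TBS)oxy]methyl}but-2-enoate
Product: 4 ethyl 4-[(TBS)oxy]-3-{[(TBS)oxy]methyl}butanoate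
Conditions: H2 (1 atm), 10% Pd/C, EtOAc, rt
Reagents that add atoms: none
Why: Heterogeneous hydrogenation of the electron-poor trisubstituted alkene; neutral EtOAc protects the allylic silyl ethers from solvolysis, and C12 stays prochiral.

Step 3
Reactants: 4 ethyl 4-[(TBS)oxy]-3-{[(TBS)oxy]methyl}butanoate
Product: 5 4-[(TBS)oxy]-3-{[(TBS)oxy]methyl}butanal
Conditions: i-Bu2AlH (1.05 equiv), CH2Cl2, −78 °C; aq. Rochelle salt
Reagents that add atoms: none
Why: Partial reduction of an ester; at −78 °C the aluminium hemiacetal persists until work-up, so the aldehyde is released without over-reduction.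

Step 4
Reactants: 5 4-[(TBS)oxy]-3-{[(TBS)oxy]methyl}butanal; 6 (S)-1-amino-2-(methoxymethyl)pyrrolidine (SAMP)
Product: 7 (S,E)-N-{4-[(TBS)oxy]-3-{[(TBS)oxy]methyl}butylidene}-2-(methoxymethyl)pyrrolidin-1-amine
Conditions: CH2Cl2, 4 Å molecular sieves, 0 °C to rt
Reagents that add atoms: none
Why: Condensation of the aldehyde with the N-amino group gives the (E)-hydrazone and installs the auxiliary for the Enders alkylation.

Step 5
Reactants: 8 methyl 7-bromoheptanoate
Product: 9 methyl 7-iodoheptanoate
Conditions: NaI, acetone, reflux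
Reagents that add atoms: sodium iodide, [Na+].[I-]
Why: Finkelstein exchange driven by precipitation of NaBr; the iodide allows SN2 alkylation at very low temperature.

Step 6
Reactants: 7 (S,E)-N-{4-[(TBS)oxy]-3-{[(TBS)oxy]methyl}butylidene}-2-(methoxymethyl)pyrrolidin-1-amine; 9 methyl 7-iodoheptanoate
Product: 11 methyl (8R)-10-[(TBS)oxy]-9-{[(TBS)oxy]methyl}-8-[(E)-{[(2S)-2-(methoxymethyl)pyrrolidin-1-yl]imino}methyl]decanoate, via lithium azaenolate 10 (not isolated)
Conditions: LiN(i-Pr)2, THF, 0 °C; then 9, −100 °C to −78 °C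
Reagents that add atoms: none
Why: Enders SAMP-hydrazone alkylation: deprotonation gives the (E)-C=C, (Z)-C–N azaenolate with lithium chelated by the methoxymethyl arm, and the iodide attacks the face away from the pyrrolidine substituent, which sets C8 as R; at −100 °C displacement of the primary iodide should outrun addition to the methyl ester.

Step 7
Reactants: 11 methyl (8R)-10-[(TBS)oxy]-9-{[(TBS)oxy]methyl}-8-[(E)-{[(2S)-2-(methoxymethyl)pyrrolidin-1-yl]imino}methyl]decanoate
Product: 12 methyl (8R)-10-[(TBS)oxy]-9-{[(TBS)oxy]methyl}-8-formyldecanoate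
Conditions: O3, CH2Cl2, −78 °C; N2 purge; used at once
Reagents that add atoms: ozone, [O-][O+]=O
Why: Ozonolytic cleavage of the hydrazone C=N bond releases the aldehyde without acid or base, so C8 is not epimerised; silyl ethers and the ester are inert to ozone.

Step 8
Reactants: 12 methyl (8R)-10-[(TBS)oxy]-9-{[(TBS)oxy]methyl}-8-formyldecanoate; 13 benzyl diazoacetate
Product: 14 1-benzyl 11-methyl (4R)-4-{1,3-bis[(TBS)oxy]propan-2-yl}-3-oxoundecanedioate
Conditions: SnCl2 (10 mol%), CH2Cl2, rt
Reagents that add atoms: none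
Why: Roskamp reaction: the Lewis acid activates the aldehyde, the diazo carbon adds, and a 1,2-hydride shift with loss of N2 gives the β-keto ester, forming C9–C10 without a basic step that could touch C8.

Step 9
Reactants: 14 1-benzyl 11-methyl (4R)-4-{1,3-bis[(TBS)oxy]propan-2-yl}-3-oxoundecanedioate
Product: 15 1-benzyl 11-methyl (4R)-4-{1,3-bis[(TBS)oxy]propan-2-yl}-2-diazo-3-oxoundecanedioate
Conditions: 4-acetamidobenzenesulfonyl azide, Et3N, MeCN, 0 °C to rt
Reagents that add atoms: 4-acetamidobenzenesulfonyl azide, CC(=O)Nc1ccc(cc1)S(=O)(=O)N=[N+]=[N-]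
Why: Regitz diazo transfer to the doubly activated C10 methylene; the amine base deprotonates only between the two carbonyls, so C8 is untouched.

Step 10
Reactants: 15 1-benzyl 11-methyl (4R)-4-{1,3-bis[(TBS)oxy]propan-2-yl}-2-diazo-3-oxoundecanedioate
Product: 16 benzyl (2S,3S,4R)-2-[(TBS)oxy]-3-{[(TBS)oxy]methyl}-4-(7-methoxy-7-oxoheptyl)-5-oxocyclopentane-1-carboxylate (epimers at C1)
Conditions: Rh2(OAc)4 (1 mol%), CH2Cl2, rt
Reagents that add atoms: none
Why: Rh2(OAc)4 expels N2 from 15 to give an electrophilic divalent-rhodium carbenoid at C10, which inserts into a C–H bond five atoms away in a concerted three-centre step with retention, as in the known dirhodium-catalysed 1,5 C–H insertion of α-diazo β-keto esters next to ether oxygen. The cyclopentanone is closed by forming C10–C11 through a chair-like six-centre array of C10, C9, C8, C12, C11 and the migrating hydrogen. C12 becomes stereogenic by the choice of arm and C11 by the choice of hydrogen; C8 controls both, because only one chair places the C8 chain, the spectator silyloxymethyl arm and the C11 silyloxy group all pseudo-equatorial, which leads to the 8,12-trans, 11,12-trans product (C10 is formed as an enolisable centre and is removed in step 11). Selectivity for C11–H over the equidistant C6–H bonds rests on the silyl ether oxygen, whose lone pair stabilises the positive charge that builds up at the inserting carbon. The silyl ether oxygen is a poor donor towards the carbenoid, which holds back oxonium ylide formation, and the benzyl ester offers no alkene for cyclopropanation. Reaction on the ester side is disfavoured by the ester conformation and by ring size.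

Step 11
Reactants: 16 benzyl (2S,3S,4R)-2-[(TBS)oxy]-3-{[(TBS)oxy]methyl}-4-(7-methoxy-7-oxoheptyl)-5-oxocyclopentane-1-carboxylate
Product: 18 methyl 7-[(1R,2S,3R)-3-[(TBS)oxy]-2-{[(TBS)oxy]methyl}-5-oxocyclopentyl]heptanoate, via β-keto acid 17 (not isolated)
Conditions: H2 (1 atm), 10% Pd/C, EtOAc, rt; filter; toluene, 60 °C
Reagents that add atoms: none
Why: Hydrogenolysis of the benzyl ester gives the β-keto acid, which loses CO2 through a cyclic transition state on gentle warming; the conditions are neutral, so the β-silyloxy ketone does not eliminate and C8 keeps its more stable trans arrangement.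

Step 12
Reactants: 18 methyl 7-[(1R,2S,3R)-3-[(TBS)oxy]-2-{[(TBS)oxy]methyl}-5-oxocyclopentyl]heptanoate
Product: 19 methyl 7-[(1R,2S,3R,5S)-3-[(TBS)oxy]-2-{[(TBS)oxy]methyl}-5-hydroxycyclopentyl]heptanoate
Conditions: LiBH(s-Bu)3, THF, −78 °C; aq. NH4Cl
Reagents that add atoms: none
Why: Reduction of the cyclopentanone by a bulky trialkylborohydride from the face opposite the adjacent C8 chain and the C11 silyloxy group places the new hydroxyl cis to both (9S); the methyl ester is not reduced at −78 °C.

Step 13
Reactants: 19 methyl 7-[(1R,2S,3R,5S)-3-[(TBS)oxy]-2-{[(TBS)oxy]methyl}-5-hydroxycyclopentyl]heptanoate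
Product: 20 methyl 7-[(1R,2S,3R,5S)-3-[(TBS)oxy]-5-hydroxy-2-(hydroxymethyl)cyclopentyl]heptanoate
Conditions: camphorsulfonic acid (0.1 equiv), MeOH/CH2Cl2 (1:1), 0 °C
Reagents that add atoms: none
Why: Acid-catalysed methanolysis of silyl ethers is governed by sterics, so the primary C13 ether should cleave well before the secondary, ring-flanked C11 ether.

Step 14
Reactants: 20 methyl 7-[(1R,2S,3R,5S)-3-[(TBS)oxy]-5-hydroxy-2-(hydroxymethyl)cyclopentyl]heptanoate
Product: 21 methyl 7-[(1R,2R,3R,5S)-3-[(TBS)oxy]-2-formyl-5-hydroxycyclopentyl]heptanoate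
Conditions: TEMPO (10 mol%), PhI(OAc)2, CH2Cl2, rt
Reagents that add atoms: none
Why: Oxoammonium-mediated oxidation is selective for primary over secondary alcohols, so only C13 is oxidised; the 9-hydroxyl is trans to the formyl group and cannot form a lactol, and the near-neutral medium spares the β-silyloxy aldehyde.

Step 15
Reactants: 21 methyl 7-[(1R,2R,3R,5S)-3-[(TBS)oxy]-2-formyl-5-hydroxycyclopentyl]heptanoate; 22 dimethyl (2-oxoheptyl)phosphonate
Product: 23 methyl 7-[(1R,2R,3R,5S)-3-[(TBS)oxy]-5-hydroxy-2-[(1E)-3-oxooct-1-en-1-yl]cyclopentyl]heptanoate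
Conditions: LiCl, i-Pr2NEt, MeCN, rt
Reagents that add atoms: none
Why: Horner–Wadsworth–Emmons olefination under Masamune–Roush conditions: lithium chelation lets an amine base deprotonate the β-keto phosphonate, which avoids β-elimination of the silyloxy group, tolerates the free hydroxyl and gives the E enone.

Step 16
Reactants: 23 methyl 7-[(1R,2R,3R,5S)-3-[(TBS)oxy]-5-hydroxy-2-[(1E)-3-oxooct-1-en-1-yl]cyclopentyl]heptanoate
Product: 24 methyl 7-[(1R,2R,3R,5S)-3-[(TBS)oxy]-5-hydroxy-2-[(1E,3S)-3-hydroxyoct-1-en-1-yl]cyclopentyl]heptanoate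
Conditions: (R)-Me-CBS oxazaborolidine [(R)-1-methyl-3,3-diphenyltetrahydro-1H,3H-pyrrolo[1,2-c][1,3,2]oxazaborole], catecholborane (excess), toluene, −78 °C
Reagents that add atoms: none
Why: Corey–Bakshi–Shibata reduction: the (R)-oxazaborolidine binds the ketone with the alkenyl group as the large substituent and directs hydride to the face that gives the 15S allylic alcohol; 1,2-reduction is favoured at low temperature and the free 9-hydroxyl only consumes borane.

Step 17
Reactants: 24 methyl 7-[(1R,2R,3R,5S)-3-[(TBS)oxy]-5-hydroxy-2-[(1E,3S)-3-hydroxyoct-1-en-1-yl]cyclopentyl]heptanoate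
Product: 25 methyl 7-[(1R,2R,3R,5S)-3,5-dihydroxy-2-[(1E,3S)-3-hydroxyoct-1-en-1-yl]cyclopentyl]heptanoate (prostaglandin F1α methyl ester)
Conditions: HF·pyridine, THF, 0 °C to rt
Reagents that add atoms: none
Why: Fluoride-driven cleavage of the secondary silyl ether under buffered conditions that the allylic alcohol tolerates.

Step 18
Reactants: 25 methyl 7-[(1R,2R,3R,5S)-3,5-dihydroxy-2-[(1E,3S)-3-hydroxyoct-1-en-1-yl]cyclopentyl]heptanoate
Product: 26 7-[(1R,2R,3R,5S)-3,5-dihydroxy-2-[(1E,3S)-3-hydroxyoct-1-en-1-yl]cyclopentyl]heptanoic acid (prostaglandin F1α)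
Conditions: LiOH, THF/MeOH/H2O, rt; then 1 M HCl to pH 4
Reagents that add atoms: lithium hydroxide, [Li+].[OH-]
Why: Saponification of the methyl ester; the F-type triol has no base-sensitive β-hydroxy ketone, and acidification only to about pH 4 protects the allylic alcohol.

## Compound list

1 | 1,3-bis[(tert-butyldimethylsilyl)oxy]propan-2-one | CC(C)(C)[Si](C)(C)OCC(=O)CO[Si](C)(C)C(C)(C)C | starting material
2 | triethyl phosphonoacetate | CCOC(=O)CP(=O)(OCC)OCC | starting material
3 | ethyl 4-[(TBS)oxy]-3-{[(TBS)oxy]methyl}but-2-enoate | CCOC(=O)C=C(CO[Si](C)(C)C(C)(C)C)CO[Si](C)(C)C(C)(C)C | intermediate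
4 | ethyl 4-[(TBS)oxy]-3-{[(TBS)oxy]methyl}butanoate | CCOC(=O)CC(CO[Si](C)(C)C(C)(C)C)CO[Si](C)(C)C(C)(C)C | intermediate
5 | 4-[(TBS)oxy]-3-{[(TBS)oxy]methyl}butanal | O=CCC(CO[Si](C)(C)C(C)(C)C)CO[Si](C)(C)C(C)(C)C | intermediate
6 | (S)-1-amino-2-(methoxymethyl)pyrrolidine (SAMP) | COC[C@@H]1CCCN1N | starting material
7 | (S,E)-N-{4-[(TBS)oxy]-3-{[(TBS)oxy]methyl}butylidene}-2-(methoxymethyl)pyrrolidin-1-amine | COC[C@@H]1CCCN1/N=C/CC(CO[Si](C)(C)C(C)(C)C)CO[Si](C)(C)C(C)(C)C | intermediate
8 | methyl 7-bromoheptanoate | COC(=O)CCCCCCBr | starting material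
9 | methyl 7-iodoheptanoate | COC(=O)CCCCCCI | intermediate
10 | lithium azaenolate of 7, (E)-C=C | [Li+].COC[C@@H]1CCCN1[N-]/C=C/C(CO[Si](C)(C)C(C)(C)C)CO[Si](C)(C)C(C)(C)C | intermediate
11 | methyl (8R)-10-[(TBS)oxy]-9-{[(TBS)oxy]methyl}-8-[(E)-{[(2S)-2-(methoxymethyl)pyrrolidin-1-yl]imino}methyl]decanoate | COC[C@@H]1CCCN1/N=C/[C@H](CCCCCCC(=O)OC)C(CO[Si](C)(C)C(C)(C)C)CO[Si](C)(C)C(C)(C)C | intermediate
12 | methyl (8R)-10-[(TBS)oxy]-9-{[(TBS)oxy]methyl}-8-formyldecanoate | O=C[C@H](CCCCCCC(=O)OC)C(CO[Si](C)(C)C(C)(C)C)CO[Si](C)(C)C(C)(C)C | intermediate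
13 | benzyl diazoacetate | [N-]=[N+]=CC(=O)OCc1ccccc1 | starting material
14 | 1-benzyl 11-methyl (4R)-4-{1,3-bis[(TBS)oxy]propan-2-yl}-3-oxoundecanedioate | O=C(CC(=O)[C@H](CCCCCCC(=O)OC)C(CO[Si](C)(C)C(C)(C)C)CO[Si](C)(C)C(C)(C)C)OCc1ccccc1 | intermediate
15 | 1-benzyl 11-methyl (4R)-4-{1,3-bis[(TBS)oxy]propan-2-yl}-2-diazo-3-oxoundecanedioate | [N-]=[N+]=C(C(=O)OCc1ccccc1)C(=O)[C@H](CCCCCCC(=O)OC)C(CO[Si](C)(C)C(C)(C)C)CO[Si](C)(C)C(C)(C)C | intermediate
16 | benzyl (2S,3S,4R)-2-[(TBS)oxy]-3-{[(TBS)oxy]methyl}-4-(7-methoxy-7-oxoheptyl)-5-oxocyclopentane-1-carboxylate (epimers at C1) | O=C(OCc1ccccc1)C1C(=O)[C@H](CCCCCCC(=O)OC)[C@@H](CO[Si](C)(C)C(C)(C)C)[C@@H]1O[Si](C)(C)C(C)(C)C | intermediate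
17 | (2S,3S,4R)-2-[(TBS)oxy]-3-{[(TBS)oxy]methyl}-4-(7-methoxy-7-oxoheptyl)-5-oxocyclopentane-1-carboxylic acid | OC(=O)C1C(=O)[C@H](CCCCCCC(=O)OC)[C@@H](CO[Si](C)(C)C(C)(C)C)[C@@H]1O[Si](C)(C)C(C)(C)C | intermediate
18 | methyl 7-[(1R,2S,3R)-3-[(TBS)oxy]-2-{[(TBS)oxy]methyl}-5-oxocyclopentyl]heptanoate | C1C(=O)[C@H](CCCCCCC(=O)OC)[C@@H](CO[Si](C)(C)C(C)(C)C)[C@@H]1O[Si](C)(C)C(C)(C)C | intermediate
19 | methyl 7-[(1R,2S,3R,5S)-3-[(TBS)oxy]-2-{[(TBS)oxy]methyl}-5-hydroxycyclopentyl]heptanoate | CC(C)(C)[Si](C)(C)OC[C@@H]1[C@@H](CCCCCCC(=O)OC)[C@@H](O)C[C@H]1O[Si](C)(C)C(C)(C)C | intermediate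
20 | methyl 7-[(1R,2S,3R,5S)-3-[(TBS)oxy]-5-hydroxy-2-(hydroxymethyl)cyclopentyl]heptanoate | OC[C@@H]1[C@@H](CCCCCCC(=O)OC)[C@@H](O)C[C@H]1O[Si](C)(C)C(C)(C)C | intermediate
21 | methyl 7-[(1R,2R,3R,5S)-3-[(TBS)oxy]-2-formyl-5-hydroxycyclopentyl]heptanoate | O=C[C@@H]1[C@@H](CCCCCCC(=O)OC)[C@@H](O)C[C@H]1O[Si](C)(C)C(C)(C)C | intermediate
22 | dimethyl (2-oxoheptyl)phosphonate | CCCCCC(=O)CP(=O)(OC)OC | starting material
23 | methyl 7-[(1R,2R,3R,5S)-3-[(TBS)oxy]-5-hydroxy-2-[(1E)-3-oxooct-1-en-1-yl]cyclopentyl]heptanoate | CCCCCC(=O)/C=C/[C@@H]1[C@@H](CCCCCCC(=O)OC)[C@@H](O)C[C@H]1O[Si](C)(C)C(C)(C)C | intermediate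
24 | methyl 7-[(1R,2R,3R,5S)-3-[(TBS)oxy]-5-hydroxy-2-[(1E,3S)-3-hydroxyoct-1-en-1-yl]cyclopentyl]heptanoate | CCCCC[C@H](O)/C=C/[C@@H]1[C@@H](CCCCCCC(=O)OC)[C@@H](O)C[C@H]1O[Si](C)(C)C(C)(C)C | intermediate
25 | methyl 7-[(1R,2R,3R,5S)-3,5-dihydroxy-2-[(1E,3S)-3-hydroxyoct-1-en-1-yl]cyclopentyl]heptanoate | CCCCC[C@H](O)/C=C/[C@@H]1[C@@H](CCCCCCC(=O)OC)[C@@H](O)C[C@H]1O | intermediate
26 | 7-[(1R,2R,3R,5S)-3,5-dihydroxy-2-[(1E,3S)-3-hydroxyoct-1-en-1-yl]cyclopentyl]heptanoic acid (prostaglandin F1α) | CCCCC[C@H](O)/C=C/[C@@H]1[C@@H](CCCCCCC(=O)O)[C@@H](O)C[C@H]1O | target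

## Step count and risk

Total step count: 18. Longest linear sequence: 17 steps (1 to 26 through steps 1–4 and 6–18; step 5 prepares iodide 9).

**Step 10 (key step).** The most likely failure is incomplete discrimination between the two diastereotopic silyloxymethyl arms, or between the two hydrogens of the chosen arm, together with competing insertion into the unactivated C6–H bonds. The only bias between the arms is conformational, and the chain C–H bonds are at the same distance from C10. The fallback closes the ring before the chain is attached and lets a chiral catalyst choose the arm. It sets out from aldehyde 5. Roskamp homologation with 13 would give benzyl 5-[(TBS)oxy]-4-{[(TBS)oxy]methyl}-3-oxopentanoate F1, and diazo transfer would give benzyl 2-diazo-5-[(TBS)oxy]-4-{[(TBS)oxy]methyl}-3-oxopentanoate F2. Insertion with a chiral dirhodium carboxylate such as Rh2(S-PTTL)4 (dirhodium tetrakis[N-phthaloyl-(S)-tert-leucinate]) or its mirror image, chosen to select the required enantiotopic arm, would give benzyl (2S,3S)-2-[(TBS)oxy]-3-{[(TBS)oxy]methyl}-5-oxocyclopentane-1-carboxylate F3. The dianion of F3 (two equivalents of LiN(i-Pr)2) would then be alkylated at C8 by iodide 9, anti to the C12 arm, which returns to the route at 16. This variant has no C6–H bond at the insertion stage.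

**Step 6.** The most likely failure is slow displacement at the β-branched azaenolate, which would let addition to the ester carbonyl of 9 or proton transfer compete. The fallback sets C8 through an imide enolate, which is far less basic, and sets out from ester 4.
- Saponification would give 4-[(TBS)oxy]-3-{[(TBS)oxy]methyl}butanoic acid F4.
- Mixed-anhydride acylation of lithiated (R)-4-benzyl-1,3-oxazolidin-2-one would give (4R)-4-benzyl-3-{4-[(TBS)oxy]-3-{[(TBS)oxy]methyl}butanoyl}-1,3-oxazolidin-2-one F5.
- Commercial methyl 7-hydroxyheptanoate F6 would be converted with Tf2O and 2,6-lutidine into methyl 7-{[(trifluoromethyl)sulfonyl]oxy}heptanoate F7, an electrophile reactive enough for an imide enolate.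
- Evans alkylation of the NaN(SiMe3)2 enolate of F5 with F7 would give methyl (8R)-8-{[(4R)-4-benzyl-2-oxo-1,3-oxazolidin-3-yl]carbonyl}-10-[(TBS)oxy]-9-{[(TBS)oxy]methyl}decanoate F8.
- LiOH/H2O2 would release (2R)-2-{1,3-bis[(TBS)oxy]propan-2-yl}-9-methoxy-9-oxononanoic acid F9 without touching the methyl ester.
- Activation with 1,1'-carbonyldiimidazole and C-acylation of Mg(O2CCH2CO2Bn)2 would return to the route at 14.

**Step 8.** The most likely failure is partial epimerisation of C8 in the α-branched aldehyde under the Lewis acid, or a sluggish hydride shift at the hindered carbinol carbon. The fallback sets out from 12. Lithiated 13 (LiN(i-Pr)2, THF, −78 °C) would add to give 1-benzyl 11-methyl (4R)-4-{1,3-bis[(TBS)oxy]propan-2-yl}-2-diazo-3-hydroxyundecanedioate F10 (carbinol epimers). Oxidation with Dess–Martin periodinane would return to the route at 15, bypassing 14 and step 9.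

**Step 13.** The most likely failure is loss of selectivity between the primary and the secondary silyl ether, or silyl migration to the free 9-hydroxyl. The fallback gives up the differentiation and sets out from 19.
- HF·pyridine would remove both silyl groups to give methyl 7-[(1R,2S,3R,5S)-3,5-dihydroxy-2-(hydroxymethyl)cyclopentyl]heptanoate F11.
- TEMPO/PhI(OAc)2 would oxidise only the primary alcohol to methyl 7-[(1R,2R,3R,5S)-2-formyl-3,5-dihydroxycyclopentyl]heptanoate F12.
- Olefination with 22 under the conditions of step 15 would give methyl 7-[(1R,2R,3R,5S)-3,5-dihydroxy-2-[(1E)-3-oxooct-1-en-1-yl]cyclopentyl]heptanoate F13.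
- Oxazaborolidine-mediated reduction with excess catecholborane would return to the route at 25.

**Step 16.** The most likely failure is poor facial selectivity at C15, because the borate formed at the free 9-hydroxyl may disturb binding of the ketone to the catalyst, with some conjugate reduction as a side path. The fallback removes the free hydroxyl and sets out from 23. Silylation with TBSOTf and 2,6-lutidine would give methyl 7-[(1R,2R,3R,5S)-3,5-bis[(TBS)oxy]-2-[(1E)-3-oxooct-1-en-1-yl]cyclopentyl]heptanoate F14. The same reduction on this fully protected enone would give methyl 7-[(1R,2R,3R,5S)-3,5-bis[(TBS)oxy]-2-[(1E,3S)-3-hydroxyoct-1-en-1-yl]cyclopentyl]heptanoate F15. HF·pyridine would remove both silyl groups and return to the route at 25.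

## Further compounds

F1 | step 10 | benzyl 5-[(TBS)oxy]-4-{[(TBS)oxy]methyl}-3-oxopentanoate | O=C(CC(=O)CC(CO[Si](C)(C)C(C)(C)C)CO[Si](C)(C)C(C)(C)C)OCc1ccccc1
F2 | step 10 | benzyl 2-diazo-5-[(TBS)oxy]-4-{[(TBS)oxy]methyl}-3-oxopentanoate | [N-]=[N+]=C(C(=O)OCc1ccccc1)C(=O)CC(CO[Si](C)(C)C(C)(C)C)CO[Si](C)(C)C(C)(C)C
F3 | step 10 | benzyl (2S,3S)-2-[(TBS)oxy]-3-{[(TBS)oxy]methyl}-5-oxocyclopentane-1-carboxylate | O=C(OCc1ccccc1)C1C(=O)C[C@@H](CO[Si](C)(C)C(C)(C)C)[C@@H]1O[Si](C)(C)C(C)(C)C
F4 | step 6 | 4-[(TBS)oxy]-3-{[(TBS)oxy]methyl}butanoic acid | OC(=O)CC(CO[Si](C)(C)C(C)(C)C)CO[Si](C)(C)C(C)(C)C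
F5 | step 6 | (4R)-4-benzyl-3-{4-[(TBS)oxy]-3-{[(TBS)oxy]methyl}butanoyl}-1,3-oxazolidin-2-one | O=C(CC(CO[Si](C)(C)C(C)(C)C)CO[Si](C)(C)C(C)(C)C)N1[C@H](Cc2ccccc2)COC1=O
F6 | step 6 | methyl 7-hydroxyheptanoate | COC(=O)CCCCCCO
F7 | step 6 | methyl 7-{[(trifluoromethyl)sulfonyl]oxy}heptanoate | COC(=O)CCCCCCOS(=O)(=O)C(F)(F)F
F8 | step 6 | methyl (8R)-8-{[(4R)-4-benzyl-2-oxo-1,3-oxazolidin-3-yl]carbonyl}-10-[(TBS)oxy]-9-{[(TBS)oxy]methyl}decanoate | O=C([C@H](CCCCCCC(=O)OC)C(CO[Si](C)(C)C(C)(C)C)CO[Si](C)(C)C(C)(C)C)N1[C@H](Cc2ccccc2)COC1=O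
F9 | step 6 | (2R)-2-{1,3-bis[(TBS)oxy]propan-2-yl}-9-methoxy-9-oxononanoic acid | OC(=O)[C@H](CCCCCCC(=O)OC)C(CO[Si](C)(C)C(C)(C)C)CO[Si](C)(C)C(C)(C)C
F10 | step 8 | 1-benzyl 11-methyl (4R)-4-{1,3-bis[(TBS)oxy]propan-2-yl}-2-diazo-3-hydroxyundecanedioate (carbinol epimers) | [N-]=[N+]=C(C(=O)OCc1ccccc1)C(O)[C@H](CCCCCCC(=O)OC)C(CO[Si](C)(C)C(C)(C)C)CO[Si](C)(C)C(C)(C)C
F11 | step 13 | methyl 7-[(1R,2S,3R,5S)-3,5-dihydroxy-2-(hydroxymethyl)cyclopentyl]heptanoate | OC[C@@H]1[C@@H](CCCCCCC(=O)OC)[C@@H](O)C[C@H]1O
F12 | step 13 | methyl 7-[(1R,2R,3R,5S)-2-formyl-3,5-dihydroxycyclopentyl]heptanoate | O=C[C@@H]1[C@@H](CCCCCCC(=O)OC)[C@@H](O)C[C@H]1O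
F13 | step 13 | methyl 7-[(1R,2R,3R,5S)-3,5-dihydroxy-2-[(1E)-3-oxooct-1-en-1-yl]cyclopentyl]heptanoate | CCCCCC(=O)/C=C/[C@@H]1[C@@H](CCCCCCC(=O)OC)[C@@H](O)C[C@H]1O
F14 | step 16 | methyl 7-[(1R,2R,3R,5S)-3,5-bis[(TBS)oxy]-2-[(1E)-3-oxooct-1-en-1-yl]cyclopentyl]heptanoate | CCCCCC(=O)/C=C/[C@@H]1[C@@H](CCCCCCC(=O)OC)[C@@H](O[Si](C)(C)C(C)(C)C)C[C@H]1O[Si](C)(C)C(C)(C)C
F15 | step 16 | methyl 7-[(1R,2R,3R,5S)-3,5-bis[(TBS)oxy]-2-[(1E,3S)-3-hydroxyoct-1-en-1-yl]cyclopentyl]heptanoate | CCCCC[C@H](O)/C=C/[C@@H]1[C@@H](CCCCCCC(=O)OC)[C@@H](O[Si](C)(C)C(C)(C)C)C[C@H]1O[Si](C)(C)C(C)(C)C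
A1 | alternative 1 | succinaldehyde (butanedial) | O=CCC=O
A2 | alternative 1 | cis-fused bicyclic enal lactol, 2-hydroxy-3,3a,6,6a-tetrahydro-2H-cyclopenta[b]furan-5-carbaldehyde (anomers) | O=CC1=C[C@H]2CC(O)O[C@H]2C1
A3 | alternative 2 | tert-butyl{[(1R,4S)-4-(1-ethoxy-2-iodoethoxy)cyclopent-2-en-1-yl]oxy}dimethylsilane (acetal epimers) | CCOC(CI)O[C@H]1C[C@@H](O[Si](C)(C)C(C)(C)C)C=C1
A4 | alternative 2 | 2-(trimethylsilyl)oct-1-en-3-one | CCCCCC(=O)C(=C)[Si](C)(C)C
A5 | alternative 2 | bicyclic ethyl acetal with 11-O-TBS group and α-trimethylsilyl ketone side chain (acetal and C14 epimers) | CCCCCC(=O)C([Si](C)(C)C)C[C@@H]1[C@H]2CC(OCC)O[C@H]2C[C@H]1O[Si](C)(C)C(C)(C)C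
A6 | alternative 3 | (8Z,11Z,14Z)-icosa-8,11,14-trienoic acid (dihomo-γ-linolenic acid) | CCCCC/C=C\C/C=C\C/C=C\CCCCCCC(=O)O
A7 | alternative 3 | prostaglandin G1, the 9,11-endoperoxide 15-hydroperoxide | CCCCC[C@H](OO)/C=C/[C@@H]1[C@@H](CCCCCCC(=O)O)[C@@H]2C[C@H]1OO2
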